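**Retrosynthetic overview**
1. Target ⇒ bridgehead acylation (C1) and bridgehead geranylation (C5) of the bare cage trione.
2. Cage trione ⇒ face-selective hydrogenation of a C10=C11 cage alkene, which sets C11.
3. Cage alkene ⇒ oxidative radical closure of ring A and of the C7–C10 bridge from a spiro-trione that carries a 1,1-dimethylallyl group.
4. The hindered C1–C8 bond ⇒ [3,3] shift of an enol prenyl ether. The pivotal bond of the route is the C9–O ether bond, made from an achiral spiro-trione and prenol.
5. Spiro-trione ⇒ dearomatising 5-exo closure of an alkylphloroglucinol. Ring order: ring B (arene) → cyclopentane → ring A → the two seven-membered bridges.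

Cage numbering used below: C1 (isobutyryl), C2 (C=O), C3 (fusion carbon), C4 (C=O), C5 (geranyl), C6 (CH2), C7 (CH), C8 (CMe2), C9 (C=O between C1 and C5), C10 (CH2 on C7), C11 (CH bonded to C3, C10, C12), C12 (CMe2), C13 and C14 (CH2CH2 back to C3).

Assumption: enolisable triones are drawn as one tautomer, and whichever antipode of the step 5 catalyst gives 8 is chosen after a first trial run.

**Step 1**
Reactants: 1 phloroglucinol; 2 3,3-dimethylpent-4-enoic acid
Product: 3 1-(2,4,6-trihydroxyphenyl)-3,3-dimethylpent-4-en-1-one
Conditions: BF3·OEt2 (solvent), 70 °C; aq NaOAc work-up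
Reagents that add atoms: none
Why: Friedel–Crafts C-acylation of the very electron-rich arene stops at mono-acylation because the chelated aryl ketone is deactivated, and the neopentyl-type vinyl group is a poor proton acceptor; no stereocentre is formed.

**Step 2**
Reactants: 3 1-(2,4,6-trihydroxyphenyl)-3,3-dimethylpent-4-en-1-one
Product: 4 2-(3,3-dimethylpent-4-en-1-yl)benzene-1,3,5-triol
Conditions: Et3SiH (2.5 equiv), CF3CO2H, 0 °C → rt
Reagents that add atoms: none
Why: Ionic hydrogenation takes the strongly stabilised benzylic cation down to CH2 (C14), while a monosubstituted alkene is not reduced under these conditions; no stereocentre is formed.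

**Step 3**
Reactants: 4 2-(3,3-dimethylpent-4-en-1-yl)benzene-1,3,5-triol
Product: 5 2,2-dimethyl-1-methylidenespiro[4.5]decane-6,8,10-trione (achiral)
Conditions: Mn(OAc)3·2H2O (2.1 equiv), Cu(OAc)2·H2O (0.3 equiv), degassed AcOH, 25 °C
Reagents that add atoms: none
Why: In this Snider-type oxidative free-radical cyclisation, trivalent manganese makes the C3 radical of the triketo tautomer, which closes 5-exo onto the vinyl group (helped by the gem-dimethyl effect), and divalent copper oxidises the primary C10 radical with loss of the C11 hydrogen to give the exocyclic C10=C11 alkene; the product has a mirror plane.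

**Step 4**
Reactants: 5 2,2-dimethyl-1-methylidenespiro[4.5]decane-6,8,10-trione; 6 prenol (3-methylbut-2-en-1-ol)
Product: 7 2,2-dimethyl-1-methylidene-8-[(3-methylbut-2-en-1-yl)oxy]spiro[4.5]dec-7-ene-6,10-dione
Conditions: PPh3, DIAD, THF, 0 °C
Reagents that add atoms: none
Why: In this Mitsunobu etherification the vinylogous acid (pKa about 5) reacts through its least hindered oxygen (on C9) by SN2 at the primary allylic carbon, and this C–O bond programmes delivery of CMe2 to a ring carbon; ethers formed at the other oxygens would give the same constitution after [3,3] shift, and the two enol-ether tautomers of 7 are rapidly interconverting mirror images, so no fixed stereocentre exists yet.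

**Step 5**
Reactants: 7 2,2-dimethyl-1-methylidene-8-[(3-methylbut-2-en-1-yl)oxy]spiro[4.5]dec-7-ene-6,10-dione
Product: 8 (5R)-6-hydroxy-2,2-dimethyl-7-(2-methylbut-3-en-2-yl)-1-methylidenespiro[4.5]dec-6-ene-8,10-dione
Conditions: N,N'-bis[trans-2-(2,5-dimethylpyrrol-1-yl)cyclohexyl]guanidinium tetrakis[3,5-bis(trifluoromethyl)phenyl]borate (20 mol %, enantiomer giving (5R)-8), hexanes–CH2Cl2, 35 °C
Reagents that add atoms: none
Why: Proposed new method: a hydrogen-bond-donor-catalysed, desymmetrising Claisen rearrangement run as a dynamic kinetic process, in which the C9=C1 and C9=C5 enol-ether tautomers of 7 are mirror images that interconvert by proton shift, the chiral guanidinium ion binds the ether oxygen and the conjugated carbonyl of one tautomer and lowers its chair transition state, so the prenyl terminus goes to one of the two enantiotopic ring carbons, which forms the hindered C1–C8 bond and makes the spiro carbon C3 a defined stereocentre (C1 then enolises); closest known reaction type: guanidinium-catalysed enantioselective Claisen rearrangement of O-allyl beta-keto esters.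

**Step 6**
Reactants: 8 (5R)-6-hydroxy-2,2-dimethyl-7-(2-methylbut-3-en-2-yl)-1-methylidenespiro[4.5]dec-6-ene-8,10-dione
Product: 9 cage enetrione (C10=C11 alkene, H at C1 and C5; C1, C3, C5 and C7 configured as in the target)
Conditions: Mn(OAc)3·2H2O (2.2 equiv), Cu(OAc)2·H2O (0.2 equiv), degassed AcOH, 5 mM, 45 °C
Reagents that add atoms: none
Why: In this Snider-type tandem oxidative radical cyclisation the C5 radical closes 6-endo onto the terminal vinyl carbon C6 (the normal mode for 2-oxohex-5-enyl radicals, reinforced by the allylic quaternary C8), the C7 radical adds across the ring to the terminal carbon C10 of the methylidene group, and divalent copper removes a C10 hydrogen from the tertiary C11 radical; C1 equilibrates through its enol, and only closure on the face of ring B that carries C11 can complete the cage, so C3 dictates C1, C5 and C7.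

**Step 7**
Reactants: 9 cage enetrione
Product: 10 cage trione (H at C1 and C5; all five stereocentres as in the target)
Conditions: H2 (20 bar), Pd/C (10 wt %), EtOAc, 40 °C
Reagents that add atoms: none
Why: Heterogeneous syn-hydrogenation reaches the alkene only from the C4/C6 flank, because one C8 methyl group covers the C2/C8 flank, so H-11 ends on the C4 side and C12 is pushed to the C2 side, as the target requires.

**Step 8**
Reactants: 10 cage trione; 11 geranyl bromide
Product: 12 C5-geranyl cage trione (H at C1)
Conditions: LiN(i-Pr)2 (1.1 equiv), THF, −78 °C; then 11, −78 → 0 °C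
Reagents that add atoms: none
Why: In this bridgehead lithiation–alkylation the only acidic hydrogens are the two bridgehead C–H bonds flanked by two carbonyls, the one next to CH2 (C5) is removed faster than the one next to CMe2 (C1), and substitution occurs with retention because the bridgehead cannot invert.

**Step 9**
Reactants: 12 C5-geranyl cage trione; 13 isobutyryl chloride
Product: 14 target CNP0313870.1
Conditions: LiN(i-Pr)2 (1.5 equiv), THF, −78 → −40 °C; then 13, −78 °C
Reagents that add atoms: none
Why: In this bridgehead lithiation–C-acylation C1–H is the last acidic site, O-acylation is impossible for a bridgehead carbanion, and the configuration at C1 is held by the cage.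

**Compound list**
1 | phloroglucinol | Oc1cc(O)cc(O)c1 | starting material
2 | 3,3-dimethylpent-4-enoic acid | C=CC(C)(C)CC(=O)O | starting material
3 | 1-(2,4,6-trihydroxyphenyl)-3,3-dimethylpent-4-en-1-one | C=CC(C)(C)CC(=O)c1c(O)cc(O)cc1O | intermediate
4 | 2-(3,3-dimethylpent-4-en-1-yl)benzene-1,3,5-triol | C=CC(C)(C)CCc1c(O)cc(O)cc1O | intermediate
5 | 2,2-dimethyl-1-methylidenespiro[4.5]decane-6,8,10-trione | C=C1C(C)(C)CCC12C(=O)CC(=O)CC2=O | intermediate
6 | prenol | CC(C)=CCO | starting material
7 | 2,2-dimethyl-1-methylidene-8-[(3-methylbut-2-en-1-yl)oxy]spiro[4.5]dec-7-ene-6,10-dione | C=C1C(C)(C)CCC12C(=O)C=C(OCC=C(C)C)CC2=O | intermediate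
8 | (5R)-6-hydroxy-2,2-dimethyl-7-(2-methylbut-3-en-2-yl)-1-methylidenespiro[4.5]dec-6-ene-8,10-dione | C=C1C(C)(C)CC[C@]1(C(=O)CC2=O)C(O)=C2C(C)(C)C=C | intermediate
9 | cage enetrione (C10=C11) | [C@@H]12C[C@H]3C=C4C(C)(C)CC[C@]4(C1=O)C(=O)[C@@H](C2=O)C3(C)C | intermediate
10 | cage trione | [C@@H]12C[C@H]3C[C@@H]4C(C)(C)CC[C@]4(C1=O)C(=O)[C@@H](C2=O)C3(C)C | intermediate
11 | geranyl bromide | CC(C)=CCC/C(C)=C/CBr | starting material
12 | C5-geranyl cage trione | CC(C)=CCC/C(C)=C/C[C@@]12C[C@H]3C[C@@H]4C(C)(C)CC[C@]4(C1=O)C(=O)[C@@H](C2=O)C3(C)C | intermediate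
13 | isobutyryl chloride | CC(C)C(=O)Cl | starting material
14 | target CNP0313870.1 | CC(C)=CCC/C(C)=C/C[C@@]12C[C@H]3C[C@@H]4C(C)(C)CC[C@]4(C1=O)C(=O)[C@@](C(=O)C(C)C)(C2=O)C3(C)C | target

Total steps: 9. Longest linear sequence: 9.

**Steps most likely to fail**

*Step 5 (the new step).* The catalyst may not tell the two tautomers apart. The fallback sets out from 7 and comes back at 12.
- Heating 7 in toluene at 110 °C (uncatalysed Claisen rearrangement) gives 8 together with its mirror image, ent-spiro-trione F1.
- Steps 6 and 7 as written give 9 with ent-cage enetrione F2, and then 10 with ent-cage trione F3.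
- The racemate is resolved in the geranylation step by kinetic resolution. This uses the dilithium salt of N,N'-bis(1-phenylethyl)-1,2-diphenylethane-1,2-diamine (0.55 equiv; all four centres of like configuration, whichever enantiomer delivers 12) with LiCl in THF at −78 °C, followed by 11.
- Chiral lithium amide bridgehead deprotonation is a known resolution for this ketone class. It gives 12 and leaves F3 behind.

*Step 6.* Ring A may form on the wrong face of ring B, or the C7 radical may be oxidised before it reaches C10. The fallback sets out from 8 and comes back at 9.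
- The oxidation is run with Cu(OAc)2·H2O raised to 1.0 equiv, so that it stops on purpose after the first ring at the bicyclic diene F4 (C6=C7 alkene, methylidene group kept).
- The bridge is then closed by acid rather than by a radical, with CF3SO3H (10 mol %) in CH2Cl2 at −20 °C.
- This is a transannular cation–olefin cyclisation of the kind that turns 3,7-dimethylidenebicyclo[3.3.1]nonanes into adamantanes: a proton adds to C6, C10 attacks C7, and a proton is lost from C10.

*Step 9.* Acylation next to the quaternary C8 may be too slow, and the acid chloride may be consumed by the amide base. The fallback sets out from 12 and comes back at 14.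
- The lithiated bridgehead is trapped with the smaller electrophile isobutyraldehyde to give the bridgehead carbinol F5 (either carbinol epimer).
- F5 is oxidised with Dess–Martin periodinane in CH2Cl2 to 14.

**Further compounds**
F1 | step 5 | ent-spiro-trione, (5S)-6-hydroxy-2,2-dimethyl-7-(2-methylbut-3-en-2-yl)-1-methylidenespiro[4.5]dec-6-ene-8,10-dione | C=C1C(C)(C)CC[C@@]1(C(=O)CC2=O)C(O)=C2C(C)(C)C=C
F2 | step 5 | ent-cage enetrione | [C@H]12C[C@@H]3C=C4C(C)(C)CC[C@@]4(C1=O)C(=O)[C@H](C2=O)C3(C)C
F3 | step 5 | ent-cage trione | [C@H]12C[C@@H]3C[C@H]4C(C)(C)CC[C@@]4(C1=O)C(=O)[C@H](C2=O)C3(C)C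
F4 | step 6 | bicyclic diene (bicyclo[3.3.1]non-6-ene-2,4,9-trione, 8,8-dimethyl, spiro-fused at C3 to 3,3-dimethyl-2-methylidenecyclopentane) | [C@@H]12C=CC(C)(C)[C@H](C2=O)C(=O)[C@@]3(C1=O)CCC(C)(C)C3=C
F5 | step 9 | bridgehead carbinol (C1 carries CH(OH)CHMe2) | CC(C)=CCC/C(C)=C/C[C@@]12C[C@H]3C[C@@H]4C(C)(C)CC[C@]4(C1=O)C(=O)[C@@](C(O)C(C)C)(C2=O)C3(C)C
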